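Read the stillness of the noon and midnight runs as dead catalyst, not slow catalyst: noon reads 5.1% target at 10.0 s and 4.7% at 90.0 s, and both runs charged more impurity than free catalyst.

| setting | dusk | noon | midnight | flask |
|---|---|---|---|---|
| starting material | 0.58 M | 0.58 M | 0.58 M | 0.58 M |
| second substrate | 2 equiv | 2 equiv | 2 equiv | 2.00 equiv |
| free catalyst | 1.1 mol% | 1.1 mol% | 0.55 mol% | 1.1 mol% |
| impurity | 2.6 mM | 11 mM | 5.3 mM | 5.3 mM |
| remark | run made earlier | run made earlier | run made earlier |  |

- dusk (time / s: target / %, starting material / %): 10.0: 98.5, 2.4; 15.0: 99.5, 0.2; 25.0: 99.6, 0.3; 50.0: 99.8, 0; 90.0: 99.5, 0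
- noon (time / s: target / %, starting material / %): 10.0: 5.1, 95.5; 25.0: 5.8, 95.5; 40.0: 5.2, 94.6; 60.0: 5.5, 95.0; 90.0: 4.7, 95.2
- midnight (time / s: target / %, starting material / %): 20.0: 4.6, 94.9; 40.0: 5.3, 95.2; 60.0: 6.5, 93.9; 80.0: 5.0, 94.6; 90.0: 4.8, 94.2

(readings scatter by 0.5 percentage points)

- no earlier run changes the charge of second substrate; that part of a forecast is a guess

* apparent order in free catalyst when 5.0% of the starting material are converted (percent change of the rate of making target for one percent more free catalyst charged)
* factor on the rate of making target when 5.0% of the starting material are converted if second substrate is charged twice over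

Take over this flask on the reckoning that impurity kills free catalyst one for one while target forms, so target = K ln(charged [impurity] / present [impurity]); the noon plateau reads K = 6.06%. At 5.0% conversion expect 2.32 mM impurity in the flask, hence live catalyst, charged less consumed, of 3.40 mM. In this reckoning K ties [impurity] to conversion whatever the loading, so added catalyst goes straight into live catalyst, and the order is charged over live, 1.87 by my reckoning. Expect the impurity of this flask, the limiting reagent of this poisoning at 5.3 mM against 6.38 mM of catalyst charged, to be used up; the live catalyst that stays is 1.08 mM, the surplus, catalyst charged less impurity charged. Do not touch second substrate: no run varies it, and my guess for doubling it is no change.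

The forecast gives an order of 1.9 and a factor of 2.7 on doubling second substrate, where my guess is no change, and holds of the order that “Extra catalyst adds directly to this”.

The flask gives an order of 1.9 and a factor of 0.782.

    starting material + free catalyst ⇌ catalyst intermediate A (K = 5.80 L mol⁻¹, k = 290 L mol⁻¹ s⁻¹)
    second substrate + free catalyst ⇌ catalyst intermediate B (K = 0.750 L mol⁻¹, k = 21.0 L mol⁻¹ s⁻¹)
    catalyst intermediate A → free catalyst + target (k = 120 s⁻¹)
    catalyst intermediate B → free catalyst + second product (k = 6.10 s⁻¹)
    free catalyst + impurity → spent catalyst (k = 3400 L mol⁻¹ s⁻¹)

Of the turnover up to 2.00 min, the flask does half of the step to target by 0.106 min and half of the step from second substrate into catalyst intermediate B by 0.982 min. At that time 74.6% of the charge of second substrate stands in the flask, with target at >99.9%. At 0.200 min the flask holds 83.1% of its catalyst as spent catalyst and 16.9% as free catalyst and catalyst intermediates A and B, and its surplus of 1.08 mM is 16.9% of the charge. The dusk run's surplus is 3.78 mM, and it read 98.5% target at 10.0 s.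

The runs were generated by integration for an exercise.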